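# Proposed synthesis of CNP0132298.1 through a transannular Ireland–Claisen rearrangement of a δ-lactone dienolate

## Analysis of the target

The target is a trans-fused hexahydroinden-2-one. Ring A is a cyclohexene (C3a, C4, C5, C6, C7, C7a; C6=C7, ethyl on C7) and ring B a cyclopentanone (C1, C2, C3, C3a, C7a) whose carbonyl C2 lies between two ethyl-bearing methines. Six contiguous stereocentres are present: C1, C3, C3a, C4, C5 and C7a. C4 (ethyl, carboxyl) and C5 (ethyl, (E)-styryl) are adjacent quaternary carbons; their ethyl groups are cis to each other and to H-7a, whereas carboxyl, styryl and H-3a lie on the other face, so the ring fusion is trans. The ethyl groups on C1 and C3 are each trans to the ring bond on the neighbouring fusion carbon; both carbons are α to the ketone, so this arrangement can be reached by equilibration and only C3a, C4, C5 and C7a need kinetic control. Sensitive features are the styryl group and the trisubstituted ring alkene (no hydrogenation, ozonolysis or dissolving metal), the epimerisable α-carbons, and a carboxyl group so hindered that its esters cannot be cleaved at the acyl carbon. The real difficulty is the C4–C5 bond, which joins two fully substituted carbons in a fixed relative configuration next to a ring-fusion stereocentre. The strategy rests on the unit C7=C6–C5–C4–CO2H: C5 is allylic to the ring alkene and bonded to the carboxyl-bearing C4, which is the product pattern of an ester-enolate Claisen shift. If C7 is tied to the carboxyl oxygen in a δ-lactone, that shift becomes transannular and stereospecific.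

## Retrosynthetic reasoning

Atom labels: target carbons carry indene numbers. In the lactones 16 to 20 the ring is O1, C2 (C=O), C3, C4, C5, C6, and the dienyl carbons are C1' (on C6) to C4'.

**29 from 28.** The acid is carried as methyl ester 28 because a free carboxyl would interfere with the ring-B closure. Only the O–CH3 bond is cut at the end, since the acyl carbon on the quaternary C4 cannot be reached by a nucleophile.

**28 from 26.** Ring B is opened at C2–C3, with H removed from C3a. This leaves aldehyde 26, a 4-pentenal whose alkene is an exocyclic propylidene on ring A. The forward hydroacylation forms the acyl–C3 bond and delivers hydrogen to C3a from the face of the acyl arm, which is what a trans fusion needs. A cut at C1–C2 or at a fusion bond would require a nucleophile or electrophile next to the quaternary C4. C3 is formed as the less stable epimer and must be equilibrated.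

**26 from 23.** These are functional-group changes only: the aldehyde comes from the silyl ether and the ester from acid 23. The silyl ether is kept until after the rearrangement because it withstands the strong base of the key step.

**23 from 20 (key disconnection).** The C4–C5 bond is cut and the carboxyl oxygen joined to C7, giving lactone 20. This is the only cut that makes both quaternary carbons in one step. The forward reaction has to enolise 20 at the γ-position of its propyl group, trap the dienolate on oxygen, and pass through a boat [3,3] shift. That shift transfers the configuration of the tertiary carbinol carbon C6 to both new centres and leaves the propylidene needed for ring B.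

**20 from 18 and 19, 18 from 16.** The C4–propyl bond of the tetrasubstituted enoate is cut, leading to enol triflate 18 and Grignard reagent 19. Cross-coupling at an sp2 carbon is preferred over an olefination because it forms the crowded alkene without a condensation at a hindered ketone. Triflate 18 comes from the vinylogous acid 16 after silylation of its primary hydroxyl (17).

**16 from 15.** The C3–C4 bond of the pyranone is cut. In the forward sense the butanoate enolate of 15 attacks the neighbouring butyrolactone carbonyl. This intramolecular Claisen condensation expands the γ-lactone to the δ-lactone and releases the primary alcohol in one operation, with C5 and C6 already in place.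

**15 from 7, 13 and 2.** The C5–C6 bond is cut as an aldol addition of the enolate of lactone 7 to dienone 13; the aldolate is capped with acid chloride 2. The 4-ethyl group of 7 controls C5 (trans addition). The chair transition state has to control C6, and this is the one stereocentre of the front end that rests on steric differentiation alone.

**13 from 8, 9 and 12.** The trisubstituted alkene is traced to a syn-carbocupration of ynoate 8 with the styryl group of 9, because this fixes the (E) geometry that decides the configuration at C5 of the target. Ester 10 is taken to ketone 13 through amide 11 and Grignard reagent 12.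

**7 from 1, 2 and 4.** The single stereocentre of lactone 7 comes from an auxiliary-controlled alkylation of imide 3 (from 1 and 2) with bromoacetate 4, followed by reduction (5 to 6) and lactonisation.

## Alternatives that were turned down

**Alternative 1:** Ring A is disconnected at C6=C7. In the forward sense, ring-closing metathesis (second-generation Grubbs catalyst) of triene A2 joins the butenyl group on C7a to one of two diastereotopic vinyl groups on C5 and gives A1.
- For: ring B, its trans fusion and four stereocentres are secure before ring A closes, the conditions are neutral, and C5 is not stereogenic until the last step. On functional-group tolerance and on the security of the ring fusion this route is stronger than the chosen one.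
- Against: the C4–C5 bond between two quaternary carbons must already exist in A2, and metathesis does nothing to make it. The closure joins a 1,1-disubstituted alkene to a neopentyl vinyl group, and the choice between the two vinyl groups rests on small conformational differences. A1 carries vinyl where the target has styryl, so a cross-metathesis on a neopentyl alkene is still needed.
- Comparison: the chosen route makes the C4–C5 bond and both quaternary configurations in its key step, with the styryl group already present.

**Alternative 2:** Rings A and B are disconnected together at C3a–C7a, C1–C2 and C2–C3. Dienyne A4, CO and Co2(CO)8 with an amine N-oxide (or [RhCl(CO)2]2) would give enone A3 in a Pauson–Khand reaction.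
- For: three C–C bonds and two rings form in one step, which is better than the chosen route on bond count per step.
- Against: A4 is an open chain in which both quaternary stereocentres must already be set without a ring to help. The ene partner is the internal alkene of a conjugated diene, and C7a is controlled only by remote centres. A3 has a C3=C3a double bond, so the trans fusion must come from conjugate reduction of a tetrasubstituted enone in the presence of the styryl group.
- Comparison: the chosen route sets C3a by intramolecular hydride delivery and needs no reduction.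

**Alternative 3:** Ring B is disconnected at C1–C7a. Rh2(OAc)4 converts diazo keto ester A6 into a carbenoid that inserts into the allylic C–H bond of the ring CH2 and gives β-keto ester A5.
- For: 1,5-insertion into a secondary allylic C–H bond is a favourable five-ring closure, and insertion into the pseudo-equatorial bond gives the trans fusion. As a ring-B closure it is probably more dependable than hydroacylation of a trisubstituted alkene.
- Against: A5 carries an ethoxycarbonyl group where the target has ethyl, so C-ethylation of a hindered β-keto ester and dealkoxycarbonylation beside a second ester are needed. Cyclopropanation of C6=C7 can compete. The cyclohexene A6, with both quaternary carbons and C3a, must still be made.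
- Comparison: the chosen route builds that cyclohexene in the key step and pays with a less secure ring-B closure, for which a fallback is given below.

Key step: step 13

## Route

Remark: 16 and 17 are written as the 4-hydroxypyranone (enol) tautomers of the β-keto lactone. Compounds 1, 2, 4, 8, 9, 12 and 19 are taken to be commercial.

Step 1
Reactants: 1 (R)-4-benzyl-1,3-oxazolidin-2-one; 2 butanoyl chloride
Product: 3 (R)-4-benzyl-3-butanoyl-1,3-oxazolidin-2-one
Conditions: n-BuLi, THF, −78 °C; then 2, −78 °C to 0 °C
Reagents that add atoms: none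
Why: N-Acylation of the lithiated oxazolidinone by the acid chloride; no stereocentre is formed and the acyl α-carbon will become C1 of the target.

Step 2
Reactants: 3 (R)-4-benzyl-3-butanoyl-1,3-oxazolidin-2-one; 4 tert-butyl bromoacetate
Product: 5 tert-butyl (3S)-3-{[(4R)-4-benzyl-2-oxo-1,3-oxazolidin-3-yl]carbonyl}pentanoate
Conditions: NaN(SiMe3)2, THF, −78 °C; then 4, −78 °C
Reagents that add atoms: none
Why: Evans alkylation: the chelated (Z)-sodium enolate is shielded on one face by the benzyl group, so the bromoacetate adds to the other face and sets the new centre as (S).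

Step 3
Reactants: 5 tert-butyl (3S)-3-{[(4R)-4-benzyl-2-oxo-1,3-oxazolidin-3-yl]carbonyl}pentanoate
Product: 6 tert-butyl (3S)-3-(hydroxymethyl)pentanoate
Conditions: LiBH4, H2O (1 equiv), Et2O, 0 °C
Reagents that add atoms: none
Why: Reductive cleavage of the N-acyl oxazolidinone frees the primary alcohol and returns the auxiliary; the tert-butyl ester is too hindered to be reduced under these conditions.

Step 4
Reactants: 6 tert-butyl (3S)-3-(hydroxymethyl)pentanoate
Product: 7 (4S)-4-ethyloxolan-2-one
Conditions: CF3CO2H, CH2Cl2, 0 °C to rt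
Reagents that add atoms: none
Why: Acid removes the tert-butyl group and the γ-hydroxy acid lactonises (acyl substitution closing a five-membered ring); no bond to the stereocentre is touched.

Step 5
Reactants: 8 ethyl pent-2-ynoate; 9 [(E)-2-bromoethenyl]benzene
Product: 10 ethyl (2E,4E)-3-ethyl-5-phenylpenta-2,4-dienoate
Conditions: 9 (2 equiv), t-BuLi (4 equiv), Et2O, −78 °C; CuI (1 equiv), THF, −40 °C; then 8, −78 °C; MeOH, then aq. NH4Cl, −78 °C
Reagents that add atoms: none
Why: Syn-carbocupration of the ynoate: styryl and copper add to the same side of the triple bond, and protonation of the α-cuprio ester at −78 °C with retention leaves styryl trans and ethyl cis to the ester. Bromine–lithium exchange keeps the (E)-styryl geometry.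

Step 6
Reactants: 10 ethyl (2E,4E)-3-ethyl-5-phenylpenta-2,4-dienoate
Product: 11 (2E,4E)-3-ethyl-N-methoxy-N-methyl-5-phenylpenta-2,4-dienamide
Conditions: MeNH(OMe)·HCl, i-PrMgCl, THF, −20 °C
Reagents that add atoms: N,O-dimethylhydroxylamine hydrochloride, CNOC.Cl
Why: Aminolysis of the ester by the chloromagnesium amide gives the Weinreb amide; the β,β-disubstituted dienoate is a poor Michael acceptor, so acyl substitution should prevail and both alkene geometries stay as they are.

Step 7
Reactants: 11 (2E,4E)-3-ethyl-N-methoxy-N-methyl-5-phenylpenta-2,4-dienamide; 12 ethylmagnesium bromide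
Product: 13 (4E,6E)-5-ethyl-7-phenylhepta-4,6-dien-3-one
Conditions: 12, THF, −20 °C to 0 °C; cold 1 M HCl quench
Reagents that add atoms: none
Why: Weinreb ketone synthesis: the chelated tetrahedral intermediate stops at single addition and releases the ethyl ketone on quench; conjugate addition is disfavoured by the β-ethyl group.

Step 8
Reactants: 7 (4S)-4-ethyloxolan-2-one; 13 (4E,6E)-5-ethyl-7-phenylhepta-4,6-dien-3-one; 2 butanoyl chloride
Product: 15 (3R,4E,6E)-5-ethyl-3-[(3R,4S)-4-ethyl-2-oxooxolan-3-yl]-7-phenylhepta-4,6-dien-3-yl butanoate, via lithium aldolate 14 (not isolated)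
Conditions: LiN(SiMe3)2, THF, −78 °C; then 13, −78 °C; then 2, −78 °C to −30 °C
Reagents that add atoms: none
Why: Aldol addition of the lactone lithium enolate to the ketone, followed by O-acylation of the tertiary aldolate before it can revert. The enolate reacts anti to its 4-ethyl group (trans lactone). At the carbonyl, a Zimmerman–Traxler chair with the ring-fixed (E)-enolate should place the dienyl group equatorial and the ethyl group axial, which gives the (R) carbinol carbon; the dienyl group is held s-cis by its cis-ethyl substituent and is therefore the bulkier one.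

Step 9
Reactants: 15 (3R,4E,6E)-5-ethyl-3-[(3R,4S)-4-ethyl-2-oxooxolan-3-yl]-7-phenylhepta-4,6-dien-3-yl butanoate
Product: 16 (5S,6R)-3,6-diethyl-6-[(1E,3E)-2-ethyl-4-phenylbuta-1,3-dien-1-yl]-4-hydroxy-5-[(2S)-1-hydroxybutan-2-yl]-5,6-dihydro-2H-pyran-2-one
Conditions: LiN(iPr)2 (2.2 equiv), THF, −78 °C to −20 °C; aq. NH4Cl
Reagents that add atoms: none
Why: Intramolecular Claisen (Dieckmann-type) condensation: the open butanoate CH2 is deprotonated in preference to the shielded lactone α-CH, and the ester enolate attacks the neighbouring lactone carbonyl through a six-membered transition state. Loss of the primary alkoxide and deprotonation of the β-keto lactone make the ring expansion irreversible; C5 and C6 are not touched.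

Step 10
Reactants: 16 (5S,6R)-3,6-diethyl-6-[(1E,3E)-2-ethyl-4-phenylbuta-1,3-dien-1-yl]-4-hydroxy-5-[(2S)-1-hydroxybutan-2-yl]-5,6-dihydro-2H-pyran-2-one
Product: 17 (5S,6R)-5-[(2S)-1-{[tert-butyl(dimethyl)silyl]oxy}butan-2-yl]-3,6-diethyl-6-[(1E,3E)-2-ethyl-4-phenylbuta-1,3-dien-1-yl]-4-hydroxy-5,6-dihydro-2H-pyran-2-one
Conditions: TBSCl, imidazole, DMF, 0 °C; aq. NaHCO3 work-up
Reagents that add atoms: tert-butyl(chloro)dimethylsilane, CC(C)(C)[Si](C)(C)Cl
Why: Silylation of the primary alcohol; any silyl group on the acidic enol oxygen is a labile vinylogous silyl ester and is lost on aqueous work-up.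

Step 11
Reactants: 17 (5S,6R)-5-[(2S)-1-{[tert-butyl(dimethyl)silyl]oxy}butan-2-yl]-3,6-diethyl-6-[(1E,3E)-2-ethyl-4-phenylbuta-1,3-dien-1-yl]-4-hydroxy-5,6-dihydro-2H-pyran-2-one
Product: 18 (5R,6R)-5-[(2S)-1-{[tert-butyl(dimethyl)silyl]oxy}butan-2-yl]-3,6-diethyl-6-[(1E,3E)-2-ethyl-4-phenylbuta-1,3-dien-1-yl]-2-oxo-5,6-dihydro-2H-pyran-4-yl trifluoromethanesulfonate
Conditions: Tf2O, Et3N, CH2Cl2, −78 °C
Reagents that add atoms: trifluoromethanesulfonic anhydride, O=S(=O)(OS(=O)(=O)C(F)(F)F)C(F)(F)F
Why: O-Sulfonylation of the vinylogous acid at the C4 oxygen gives the enol triflate. The change of descriptor at C5 is a priority effect only; no stereocentre is altered.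

Step 12
Reactants: 18 (5R,6R)-5-[(2S)-1-{[tert-butyl(dimethyl)silyl]oxy}butan-2-yl]-3,6-diethyl-6-[(1E,3E)-2-ethyl-4-phenylbuta-1,3-dien-1-yl]-2-oxo-5,6-dihydro-2H-pyran-4-yl trifluoromethanesulfonate; 19 propylmagnesium bromide
Product: 20 (5S,6R)-5-[(2S)-1-{[tert-butyl(dimethyl)silyl]oxy}butan-2-yl]-3,6-diethyl-6-[(1E,3E)-2-ethyl-4-phenylbuta-1,3-dien-1-yl]-4-propyl-5,6-dihydro-2H-pyran-2-one
Conditions: Fe(acac)3 (5 mol %), THF–NMP, −30 °C
Reagents that add atoms: none
Why: Iron-catalysed alkyl–alkenyl cross-coupling (Kumada type) of the enol triflate with the primary Grignard reagent is fast at low temperature and should outrun addition to the lactone carbonyl. It completes the tetrasubstituted enoate without touching C5 or C6.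

Step 13
Reactants: 20 (5S,6R)-5-[(2S)-1-{[tert-butyl(dimethyl)silyl]oxy}butan-2-yl]-3,6-diethyl-6-[(1E,3E)-2-ethyl-4-phenylbuta-1,3-dien-1-yl]-4-propyl-5,6-dihydro-2H-pyran-2-one
Product: 23 (1R,2S,5R,6E)-5-[(2S)-1-{[tert-butyl(dimethyl)silyl]oxy}butan-2-yl]-1,2,4-triethyl-2-[(E)-2-phenylethenyl]-6-propylidenecyclohex-3-ene-1-carboxylic acid, via silyl ketene acetal 21 (not isolated), via silyl ester 22 (not isolated)
Conditions: KN(SiMe3)2, TBSCl, DMPU, THF–toluene, −78 °C; then 80 °C; then K2CO3, MeOH–H2O, 0 °C, acidify to pH 4
Reagents that add atoms: none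
Why: The base, with the silyl chloride already present, removes a γ-hydrogen from the C4 propyl group and the extended enolate is silylated on oxygen to give the cross-conjugated ketene acetal 21, whose propylidene ethyl group turns away from the C3 ethyl group. On warming, 21 undergoes an Ireland–Claisen [3,3] shift through the array C3=C2–O1–C6–C1'=C2'; because C3 and C6 are bridged by C4–C5 the array can only be a boat, and the closest known reaction type is the Claisen rearrangement of lactone silyl ketene acetals that carry a vinyl group on the carbinol carbon. Ring A closes by suprafacial formation of the C3–C2' bond across the lactone, a sigmatropic closure and not a polar exo or endo cyclisation, while O1–C6 breaks and C6=C1' becomes the ring alkene. The new centre from C2' (C5 of the target) is fixed by the (R) configuration of C6, which holds the dienyl arm on one face of the lactone, together with the (E) geometry of C1'=C2' (ethyl cis to C6), which decides whether ethyl or styryl ends up on the carboxyl face. The new centre at C3 (C4 of the target) follows from the same face, since the bond can form only where the dienyl arm sits and the ketene acetal geometry is fixed by the ring. Both centres are thereby set relative to C5, whose side chain is trans to the dienyl arm and stays out of the folded array. The step needs γ-deprotonation at the propyl group and not at C5–H, O-silylation, and a concerted shift ahead of ionisation of the tertiary dienylic C–O bond. The first is secured by allylic strain, which turns the C5 side chain axial and leaves C5–H in the enoate plane where it is neither acidic nor accessible; the others by in-situ silylation at −78 °C in a weakly polar, acid-free medium. Mild base then cleaves silyl ester 22 and leaves the primary silyl ether intact.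

Step 14
Reactants: 23 (1R,2S,5R,6E)-5-[(2S)-1-{[tert-butyl(dimethyl)silyl]oxy}butan-2-yl]-1,2,4-triethyl-2-[(E)-2-phenylethenyl]-6-propylidenecyclohex-3-ene-1-carboxylic acid
Product: 24 methyl (1R,2S,5R,6E)-5-[(2S)-1-{[tert-butyl(dimethyl)silyl]oxy}butan-2-yl]-1,2,4-triethyl-2-[(E)-2-phenylethenyl]-6-propylidenecyclohex-3-ene-1-carboxylate
Conditions: MeI, K2CO3, DMF, rt
Reagents that add atoms: iodomethane, CI
Why: SN2 O-alkylation of the carboxylate, which is not slowed by the crowding around the acyl carbon; the ester keeps the carboxyl away from the cationic rhodium catalyst.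

Step 15
Reactants: 24 methyl (1R,2S,5R,6E)-5-[(2S)-1-{[tert-butyl(dimethyl)silyl]oxy}butan-2-yl]-1,2,4-triethyl-2-[(E)-2-phenylethenyl]-6-propylidenecyclohex-3-ene-1-carboxylate
Product: 25 methyl (1R,2S,5R,6E)-1,2,4-triethyl-5-[(2S)-1-hydroxybutan-2-yl]-2-[(E)-2-phenylethenyl]-6-propylidenecyclohex-3-ene-1-carboxylate
Conditions: HF·pyridine, THF, 0 °C to rt
Reagents that add atoms: none
Why: Fluoride-mediated desilylation under non-basic conditions, so that the doubly allylic ring hydrogen is not exposed to base and the skipped diene does not migrate.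

Step 16
Reactants: 25 methyl (1R,2S,5R,6E)-1,2,4-triethyl-5-[(2S)-1-hydroxybutan-2-yl]-2-[(E)-2-phenylethenyl]-6-propylidenecyclohex-3-ene-1-carboxylate
Product: 26 methyl (1R,2S,5R,6E)-1,2,4-triethyl-5-[(2S)-1-oxobutan-2-yl]-2-[(E)-2-phenylethenyl]-6-propylidenecyclohex-3-ene-1-carboxylate
Conditions: Dess–Martin periodinane, NaHCO3, CH2Cl2, 0 °C
Reagents that add atoms: none
Why: Dess–Martin oxidation, buffered, gives the α-branched aldehyde without touching the alkenes and with little risk to the α-stereocentre.

Step 17
Reactants: 26 methyl (1R,2S,5R,6E)-1,2,4-triethyl-5-[(2S)-1-oxobutan-2-yl]-2-[(E)-2-phenylethenyl]-6-propylidenecyclohex-3-ene-1-carboxylate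
Product: 28 methyl (1S,3S,3aR,4R,5S,7aR)-1,3,4,5,7-pentaethyl-2-oxo-5-[(E)-2-phenylethenyl]-2,3,3a,4,5,7a-hexahydro-1H-indene-4-carboxylate, via C3-epimeric keto ester 27 (not isolated)
Conditions: [Rh(dppe)(acetone)2]BF4 (10 mol %, from [Rh(nbd)(dppe)]BF4 and H2), acetone, 25 to 50 °C; then DBU (0.2 equiv), rt
Reagents that add atoms: none
Why: Intramolecular rhodium-catalysed hydroacylation of a 4-pentenal: C–H oxidative addition, syn insertion of the exocyclic alkene into Rh–H with hydride delivered to C3a from the face that carries the acyl arm (hence trans to H-7a), and C–C reductive elimination from the six-membered acyl rhodacycle close ring B. Syn addition to the (E)-propylidene first gives 27, with the C3 ethyl group cis to the C3a–C4 bond. DBU equilibrates C3 (and C1, should it have drifted at the aldehyde stage) to the all-trans arrangement of 28, which is the most stable one.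

Step 18
Reactants: 28 methyl (1S,3S,3aR,4R,5S,7aR)-1,3,4,5,7-pentaethyl-2-oxo-5-[(E)-2-phenylethenyl]-2,3,3a,4,5,7a-hexahydro-1H-indene-4-carboxylate
Product: 29 (1S,3S,3aR,4R,5S,7aR)-1,3,4,5,7-pentaethyl-2-oxo-5-[(E)-2-phenylethenyl]-2,3,3a,4,5,7a-hexahydro-1H-indene-4-carboxylic acid
Conditions: LiI, pyridine, reflux; then 1 M HCl
Reagents that add atoms: none
Why: SN2 demethylation: iodide attacks the methyl carbon, so the two quaternary carbons around the acyl group do not matter. The α-carbons are already in their thermodynamic configuration and the alkenes are inert.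

## Compound list

1 | (R)-4-benzyl-1,3-oxazolidin-2-one | O=C1N[C@H](Cc2ccccc2)CO1 | starting material
2 | butanoyl chloride | CCCC(=O)Cl | starting material
3 | (R)-4-benzyl-3-butanoyl-1,3-oxazolidin-2-one | CCCC(=O)N1[C@H](Cc2ccccc2)COC1=O | intermediate
4 | tert-butyl bromoacetate | CC(C)(C)OC(=O)CBr | starting material
5 | tert-butyl (3S)-3-{[(4R)-4-benzyl-2-oxo-1,3-oxazolidin-3-yl]carbonyl}pentanoate | CC[C@@H](CC(=O)OC(C)(C)C)C(=O)N1[C@H](Cc2ccccc2)COC1=O | intermediate
6 | tert-butyl (3S)-3-(hydroxymethyl)pentanoate | CC[C@@H](CC(=O)OC(C)(C)C)CO | intermediate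
7 | (4S)-4-ethyloxolan-2-one | CC[C@@H]1COC(=O)C1 | intermediate
8 | ethyl pent-2-ynoate | CCC#CC(=O)OCC | starting material
9 | [(E)-2-bromoethenyl]benzene | Br/C=C/c1ccccc1 | starting material
10 | ethyl (2E,4E)-3-ethyl-5-phenylpenta-2,4-dienoate | CCOC(=O)/C=C(\CC)/C=C/c1ccccc1 | intermediate
11 | (2E,4E)-3-ethyl-N-methoxy-N-methyl-5-phenylpenta-2,4-dienamide | CON(C)C(=O)/C=C(\CC)/C=C/c1ccccc1 | intermediate
12 | ethylmagnesium bromide | CC[Mg]Br | starting material
13 | (4E,6E)-5-ethyl-7-phenylhepta-4,6-dien-3-one | CCC(=O)/C=C(\CC)/C=C/c1ccccc1 | intermediate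
14 | lithium (3R,4E,6E)-5-ethyl-3-[(3R,4S)-4-ethyl-2-oxooxolan-3-yl]-7-phenylhepta-4,6-dien-3-olate | CC[C@@H]1COC(=O)[C@H]1[C@@](O[Li])(CC)/C=C(\CC)/C=C/c1ccccc1 | intermediate
15 | (3R,4E,6E)-5-ethyl-3-[(3R,4S)-4-ethyl-2-oxooxolan-3-yl]-7-phenylhepta-4,6-dien-3-yl butanoate | CC[C@@H]1COC(=O)[C@H]1[C@@](OC(=O)CCC)(CC)/C=C(\CC)/C=C/c1ccccc1 | intermediate
16 | (5S,6R)-3,6-diethyl-6-[(1E,3E)-2-ethyl-4-phenylbuta-1,3-dien-1-yl]-4-hydroxy-5-[(2S)-1-hydroxybutan-2-yl]-5,6-dihydro-2H-pyran-2-one | OC1=C(CC)C(=O)O[C@](CC)(/C=C(\CC)/C=C/c2ccccc2)[C@H]1[C@H](CC)CO | intermediate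
17 | (5S,6R)-5-[(2S)-1-{[tert-butyl(dimethyl)silyl]oxy}butan-2-yl]-3,6-diethyl-6-[(1E,3E)-2-ethyl-4-phenylbuta-1,3-dien-1-yl]-4-hydroxy-5,6-dihydro-2H-pyran-2-one | OC1=C(CC)C(=O)O[C@](CC)(/C=C(\CC)/C=C/c2ccccc2)[C@H]1[C@H](CC)CO[Si](C)(C)C(C)(C)C | intermediate
18 | (5R,6R)-5-[(2S)-1-{[tert-butyl(dimethyl)silyl]oxy}butan-2-yl]-3,6-diethyl-6-[(1E,3E)-2-ethyl-4-phenylbuta-1,3-dien-1-yl]-2-oxo-5,6-dihydro-2H-pyran-4-yl trifluoromethanesulfonate | FC(F)(F)S(=O)(=O)OC1=C(CC)C(=O)O[C@](CC)(/C=C(\CC)/C=C/c2ccccc2)[C@H]1[C@H](CC)CO[Si](C)(C)C(C)(C)C | intermediate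
19 | propylmagnesium bromide | CCC[Mg]Br | starting material
20 | (5S,6R)-5-[(2S)-1-{[tert-butyl(dimethyl)silyl]oxy}butan-2-yl]-3,6-diethyl-6-[(1E,3E)-2-ethyl-4-phenylbuta-1,3-dien-1-yl]-4-propyl-5,6-dihydro-2H-pyran-2-one (dienyl arm trans to the C5 side chain) | CCCC1=C(CC)C(=O)O[C@](CC)(/C=C(\CC)/C=C/c2ccccc2)[C@H]1[C@H](CC)CO[Si](C)(C)C(C)(C)C | intermediate
21 | tert-butyl{[(2R,3S,4E)-3-[(2S)-1-{[tert-butyl(dimethyl)silyl]oxy}butan-2-yl]-2,5-diethyl-2-[(1E,3E)-2-ethyl-4-phenylbuta-1,3-dien-1-yl]-4-propylidene-3,4-dihydro-2H-pyran-6-yl]oxy}dimethylsilane | CC/C=C1/C(CC)=C(O[Si](C)(C)C(C)(C)C)O[C@](CC)(/C=C(\CC)/C=C/c2ccccc2)[C@H]1[C@H](CC)CO[Si](C)(C)C(C)(C)C | intermediate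
22 | tert-butyl(dimethyl)silyl (1R,2S,5R,6E)-5-[(2S)-1-{[tert-butyl(dimethyl)silyl]oxy}butan-2-yl]-1,2,4-triethyl-2-[(E)-2-phenylethenyl]-6-propylidenecyclohex-3-ene-1-carboxylate | CCC1=C[C@@](/C=C/c2ccccc2)(CC)[C@](CC)(C(=O)O[Si](C)(C)C(C)(C)C)/C(=C/CC)[C@@H]1[C@H](CC)CO[Si](C)(C)C(C)(C)C | intermediate
23 | (1R,2S,5R,6E)-5-[(2S)-1-{[tert-butyl(dimethyl)silyl]oxy}butan-2-yl]-1,2,4-triethyl-2-[(E)-2-phenylethenyl]-6-propylidenecyclohex-3-ene-1-carboxylic acid | CCC1=C[C@@](/C=C/c2ccccc2)(CC)[C@](CC)(C(=O)O)/C(=C/CC)[C@@H]1[C@H](CC)CO[Si](C)(C)C(C)(C)C | intermediate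
24 | methyl (1R,2S,5R,6E)-5-[(2S)-1-{[tert-butyl(dimethyl)silyl]oxy}butan-2-yl]-1,2,4-triethyl-2-[(E)-2-phenylethenyl]-6-propylidenecyclohex-3-ene-1-carboxylate | CCC1=C[C@@](/C=C/c2ccccc2)(CC)[C@](CC)(C(=O)OC)/C(=C/CC)[C@@H]1[C@H](CC)CO[Si](C)(C)C(C)(C)C | intermediate
25 | methyl (1R,2S,5R,6E)-1,2,4-triethyl-5-[(2S)-1-hydroxybutan-2-yl]-2-[(E)-2-phenylethenyl]-6-propylidenecyclohex-3-ene-1-carboxylate | CCC1=C[C@@](/C=C/c2ccccc2)(CC)[C@](CC)(C(=O)OC)/C(=C/CC)[C@@H]1[C@H](CC)CO | intermediate
26 | methyl (1R,2S,5R,6E)-1,2,4-triethyl-5-[(2S)-1-oxobutan-2-yl]-2-[(E)-2-phenylethenyl]-6-propylidenecyclohex-3-ene-1-carboxylate | CCC1=C[C@@](/C=C/c2ccccc2)(CC)[C@](CC)(C(=O)OC)/C(=C/CC)[C@@H]1[C@H](CC)C=O | intermediate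
27 | methyl (1S,3R,3aR,4R,5S,7aR)-1,3,4,5,7-pentaethyl-2-oxo-5-[(E)-2-phenylethenyl]-2,3,3a,4,5,7a-hexahydro-1H-indene-4-carboxylate | CCC1=C[C@@](/C=C/c2ccccc2)(CC)[C@](CC)(C(=O)OC)[C@@H]2[C@@H]1[C@H](CC)C(=O)[C@@H]2CC | intermediate
28 | methyl (1S,3S,3aR,4R,5S,7aR)-1,3,4,5,7-pentaethyl-2-oxo-5-[(E)-2-phenylethenyl]-2,3,3a,4,5,7a-hexahydro-1H-indene-4-carboxylate | CCC1=C[C@@](/C=C/c2ccccc2)(CC)[C@](CC)(C(=O)OC)[C@@H]2[C@@H]1[C@H](CC)C(=O)[C@H]2CC | intermediate
29 | (1S,3S,3aR,4R,5S,7aR)-1,3,4,5,7-pentaethyl-2-oxo-5-[(E)-2-phenylethenyl]-2,3,3a,4,5,7a-hexahydro-1H-indene-4-carboxylic acid | CCC1=C[C@@](/C=C/c2ccccc2)(CC)[C@](CC)(C(=O)O)[C@@H]2[C@@H]1[C@H](CC)C(=O)[C@H]2CC | target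

## Step count and least certain steps

Total: 18 steps. Longest linear sequence: 15 steps (steps 1 to 4, then 8 to 18); the ketone branch (steps 5 to 7) joins at step 8.

**Step 13 (key step).** The base may instead remove the ring hydrogen at C5, after which β-elimination of the carboxylate opens the lactone. The tertiary dienylic C–O bond of the ketene acetal may also ionise before the concerted shift, which would lose the stereospecificity or transpose the allyl unit. Fallback, setting out from triflate 18 and returning at 23: the enolate is generated by hydride addition and not by deprotonation. Suzuki coupling of 18 with (E)-prop-1-enylboronic acid (Pd(PPh3)4, K3PO4, dioxane) should give the 4-propenyl lactone F1. 1,6-Addition of hydride (LiBH(s-Bu)3, THF, −78 °C) to its dienoate, with TBSCl present, should then give ketene acetal 21 regiospecifically, and heating and work-up as in step 13 lead to 23.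

**Step 8.** Facial selection at the ketone may be poor, because ethyl and dienyl differ less in size than the chair model assumes. Proton transfer from the ketone to the enolate and reversal of the aldol before acylation are further risks. Fallback, setting out from 7 and returning at 14: catalyst control replaces substrate control at the carbonyl face. Lactone 7 is converted (LiN(iPr)2, Me3SiCl) into the silyl ketene acetal F2. A copper fluoride–bisphosphine catalysed Mukaiyama-type addition to 13 (CuF(PPh3)3·2EtOH, tol-BINAP of the appropriate hand, (EtO)3SiF) should give, after work-up, the free tertiary alcohol F3. Deprotonation of F3 with LiN(SiMe3)2 at −78 °C gives 14, which is acylated with 2 as before.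

**Step 9.** The base may remove the lactone α-hydrogen, followed by E1cB loss of butanoate to an alkylidene lactone; alternatively the acyclic ester enolate may rearrange on its own. Fallback, setting out from 14 and returning at 16: the enolate is made reductively. Aldolate 14 is trapped with 2-bromobutanoyl bromide in place of 2 to give the bromo ester F4. SmI2 (THF, −78 °C) should then form the trivalent samarium enolate without base, and this acylates intramolecularly at the lactone carbonyl (Reformatsky type) to give 16.

**Step 17.** Insertion of the hindered trisubstituted alkene may be slower than decarbonylation of the acyl rhodium hydride, or than migration of the exocyclic alkene into conjugation. Fallback, setting out from 26 and returning at 28: chelation-assisted hydroacylation. Condensation of 26 with 3-methylpyridin-2-amine gives the aldimine F5. RhCl(PPh3)3 (toluene, 130 °C) should activate its C–H bond as a five-membered iminoacyl rhodium hydride that cannot lose CO, and cyclisation gives the ketimine F6. Aqueous acid releases 27, which DBU equilibrates to 28.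

## Further compounds

F1 | step 13 | (5S,6R)-5-[(2S)-1-{[tert-butyl(dimethyl)silyl]oxy}butan-2-yl]-3,6-diethyl-6-[(1E,3E)-2-ethyl-4-phenylbuta-1,3-dien-1-yl]-4-[(1E)-prop-1-en-1-yl]-5,6-dihydro-2H-pyran-2-one | C/C=C/C1=C(CC)C(=O)O[C@](CC)(/C=C(\CC)/C=C/c2ccccc2)[C@H]1[C@H](CC)CO[Si](C)(C)C(C)(C)C
F2 | step 8 | {[(4S)-4-ethyl-4,5-dihydrofuran-2-yl]oxy}(trimethyl)silane | CC[C@@H]1COC(O[Si](C)(C)C)=C1
F3 | step 8 | (3R,4S)-4-ethyl-3-[(3R,4E,6E)-5-ethyl-3-hydroxy-7-phenylhepta-4,6-dien-3-yl]oxolan-2-one | CC[C@@H]1COC(=O)[C@H]1[C@@](O)(CC)/C=C(\CC)/C=C/c1ccccc1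
F4 | step 9 | (3R,4E,6E)-5-ethyl-3-[(3R,4S)-4-ethyl-2-oxooxolan-3-yl]-7-phenylhepta-4,6-dien-3-yl 2-bromobutanoate (either configuration at the brominated carbon) | CC[C@@H]1COC(=O)[C@H]1[C@@](OC(=O)C(Br)CC)(CC)/C=C(\CC)/C=C/c1ccccc1
F5 | step 17 | methyl (1R,2S,5R,6E)-1,2,4-triethyl-5-{(2S)-1-[(3-methylpyridin-2-yl)imino]butan-2-yl}-2-[(E)-2-phenylethenyl]-6-propylidenecyclohex-3-ene-1-carboxylate | CCC1=C[C@@](/C=C/c2ccccc2)(CC)[C@](CC)(C(=O)OC)/C(=C/CC)[C@@H]1[C@H](CC)C=Nc1ncccc1C
F6 | step 17 | methyl (1S,3R,3aR,4R,5S,7aR)-1,3,4,5,7-pentaethyl-2-[(3-methylpyridin-2-yl)imino]-5-[(E)-2-phenylethenyl]-2,3,3a,4,5,7a-hexahydro-1H-indene-4-carboxylate | CCC1=C[C@@](/C=C/c2ccccc2)(CC)[C@](CC)(C(=O)OC)[C@@H]2[C@@H]1[C@H](CC)C(=Nc1ncccc1C)[C@@H]2CC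
A1 | alternative 1 | methyl (1S,3S,3aR,4R,5S,7aR)-5-ethenyl-1,3,4,5,7-pentaethyl-2-oxo-2,3,3a,4,5,7a-hexahydro-1H-indene-4-carboxylate | CCC1=C[C@@](C=C)(CC)[C@](CC)(C(=O)OC)[C@@H]2[C@@H]1[C@H](CC)C(=O)[C@H]2CC
A2 | alternative 1 | methyl (2R)-2-[(1R,2R,3S,5S)-2-(but-1-en-2-yl)-3,5-diethyl-4-oxocyclopentyl]-3-ethenyl-2,3-diethylpent-4-enoate | C=CC(C=C)(CC)[C@](CC)(C(=O)OC)[C@@H]1[C@@H](C(=C)CC)[C@H](CC)C(=O)[C@H]1CC
A3 | alternative 2 | methyl 1,3,4,5,7-pentaethyl-2-oxo-5-[(E)-2-phenylethenyl]-2,4,5,7a-tetrahydro-1H-indene-4-carboxylate (configuration as in the SMILES) | CCC1=C[C@@](/C=C/c2ccccc2)(CC)[C@](CC)(C(=O)OC)C=2[C@@H]1[C@H](CC)C(=O)C2CC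
A4 | alternative 2 | methyl (4Z,6E)-2-(but-1-yn-1-yl)-2,3,5-triethyl-3-[(E)-2-phenylethenyl]nona-4,6-dienoate (configuration at C2 and C3 as in the SMILES) | CC/C=C/C(CC)=C\[C@@](/C=C/c1ccccc1)(CC)[C@](CC)(C(=O)OC)C#CCC
A5 | alternative 3 | 1-ethyl 4-methyl 3,4,5,7-tetraethyl-2-oxo-5-[(E)-2-phenylethenyl]-2,3,3a,4,5,7a-hexahydro-1H-indene-1,4-dicarboxylate (trans-fused, configuration as in the SMILES) | CCC1=C[C@@](/C=C/c2ccccc2)(CC)[C@](CC)(C(=O)OC)[C@@H]2[C@@H]1[C@H](C(=O)OCC)C(=O)[C@H]2CC
A6 | alternative 3 | methyl 6-(5-diazo-6-ethoxy-4,6-dioxohexan-3-yl)-1,2,4-triethyl-2-[(E)-2-phenylethenyl]cyclohex-3-ene-1-carboxylate (configuration as in the SMILES) | CCC1=C[C@@](/C=C/c2ccccc2)(CC)[C@](CC)(C(=O)OC)[C@H](C1)[C@H](CC)C(=O)C(=[N+]=[N-])C(=O)OCC
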